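Time changes little in the autumn flask, which is the flask asked about, once 2.00 min have passed: substrate reads 1 % and then 0 %, while target stays between 37 % and 39 %.

all flasks: solid reagent 20.4 mM
- autumn: substrate 17 mM; temperature 90 °C; the very flask that is asked about, followed so far
- summer: substrate 11 mM; temperature 85 °C; run made earlier
- flask: substrate 17 mM; temperature 90 °C; time 10 min

autumn run (percent of the substrate charged)

| time / min | target / % | substrate / % |
|---|---|---|
| 0.417 | 2 | 86 |
| 1.33 | 41 | 4 |
| 2.00 | 38 | 1 |
| 3.00 | 39 | 0 |
| 5.00 | 37 | 0 |
| 6.00 | 38 | 0 |

summer run (percent of the substrate charged)

| time / s | target / % | substrate / % |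
|---|---|---|
| 10.0 | 0 | 97 |
| 12.0 | 3 | 97 |
| 20.0 | 2 | 94 |
| 30.0 | 6 | 93 |
| 50.0 | 11 | 73 |
| 80.0 | 28 | 25 |

(each reading ± 2 percentage points)

- given per volume of solution although it is solid: solid reagent
- additions bring no volume worth counting
- at the start none of the solid reagent is in solution

- north: at 10 min raise the temperature by 25 K, then wait 10 min
- east: at 10 min add substrate, 50.0 % of the amount charged, then wait 10 min
- south: change nothing and wait 10 min more
- north-west: at 10 min take out 90 % of the by-product then present, then wait 10 min

1. target, in percent of the substrate first charged, at 10 min
2. the remedy with the largest gain of target, or "none" below 2 percentage points (north / east / south / north-west / none)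
3. target present, in percent of the substrate first charged, after north
4. target present, in percent of the substrate first charged, after north-west

A first estimate for 10 min carries this flat stretch forward:

plateau = mean of the target readings from 2.00 min on = 38.0 %

The objection is a slow drift hidden in the scatter, but these readings span 2 percentage points against 2 points for a single reading, so no drift can be read and the estimate stands. A harder objection is that the plateau accounts for part of the charge:

unseen share = whole charge − plateau = 62.0 %

This unseen share, the part of the charge standing as neither substrate nor target on the plateau, might have grown out of target late. Yet the summer flask, with substrate still at 25 %, has made target per substrate used of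

28 % / (whole charge − 25 %) = 37.3 %,

about the plateau, although that flask differs in both substrate and temperature, so in the summer flask the unseen share has kept pace with target up to that reading. A fixed split between parallel routes gives this picture, but so does a fast balance, which once reached shares its pool by temperature and not by time. This reckoning therefore commits to 38.0 % at 10 min and to no gain from waiting, and leaves the rise of 25 K open.

The forecast agrees on the first point with 38 %, and goes on where this reckoning stopped: it gives 38 % after north-west, names east as best, and gives 37 % after north, holding that “Heating does nothing unless slow, hidden decay speeds up”.

The flask gives 38.2 % at 10 min, north as the best remedy with a gain of 17 points, ahead of east with 5.5 points, then 55.2 % after north and 38.2 % after north-west.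

    substrate + partner + by-product → target + 2 by-product (k = 690 L² mol⁻² s⁻¹, Ea = 38.0 kJ mol⁻¹)
    substrate + partner → target + by-product (k = 0.0940 L mol⁻¹ s⁻¹, Ea = 46.0 kJ mol⁻¹)
    substrate + target → side product (k = 1.80 L mol⁻¹ s⁻¹, Ea = 57.0 kJ mol⁻¹)
    solid reagent ⇌ partner, rate k4*(cs4 - [partner]) while solid is left; crystals form when [partner] > cs4 (solubility = 11.0 mM, k = 0.440 s⁻¹)
    target ⇌ isomer of the product (K = 1.00, k = 0.210 s⁻¹, Ea = 78.0 kJ mol⁻¹, ΔH = −45.0 kJ mol⁻¹)
    (constants at 90 °C)

The share read as unseen, 62.0 %, stands in the flask at 10.0 min as 38.2 % isomer of the product and 23.7 % side product, each side product counted twice for the substrate it holds. Target goes to the isomer with a half-life of 0.055 min by the forward rate alone, shorter than the 0.38 min towards side product with the other concentrations as charged and short against 10 min, and at 10.0 min target and isomer of the product stand level, the picture of thermodynamic control; after north the flask holds 55.2 % as target, 18 points above the forecast.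

In the neighbour flask at 75 °C, with amounts and time held, the unseen 62.0 % carried over gives target 38.0 %. That flask holds 28.4 %, with 54.0 % isomer of the product and 17.6 % side product.

(The readings are calculated on assumed constants.)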